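Ring C of the lower unit is cut across C4a′–C4′ and C2′–C3′. Ring B carries oxygen at C5′ and C8′ in a para relation, so it is a masked 1,4-benzoquinone; its C4a′=C8a′ bond and an exocyclic C1′=C2′ bond form a vinylquinone diene. Cycloaddition with a (Z)-2-selanyl silyl enol ether (C3′–C4′) gives an o-quinone methide at C1′, which the peri C4 ketone of the upper naphthoquinone captures, so one operation closes ring C and both ketal rings. The precursor is a 1,1-diarylethylene bis-quinone. Selenoxide elimination, two substrate-controlled epoxidations and desilylation finish the route; a camphanate on the C8 oxygen allows separation of the two core enantiomer series.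

Key step: step 11

Remark on numbering (used throughout): upper unit C1–C8a (C1 ketone, C2/C3 epoxide, C4 ketal carbon, C7 Cl, C8 OH; ring A is its benzenoid ring); lower unit C1′–C8a′ (C1′ quaternary carbon, C2′/C3′ epoxide, C4′ carbinol, C5′ OH, C6′ Cl, C8′ ether oxygen; ring B benzenoid, ring C carbocyclic). The units are joined by C5–C1′, C4–O–C1′ and C4–O–C8′. With this numbering the target is 2S,3R,4S,1′S,2′R,3′R,4′S; the SMILES strings are authoritative.

Remark on the chemistry: compounds 1, 2, 8 and 14, (1S)-(−)-camphanic chloride and PhSeCl are assumed to be commercial. The absolute configuration is not induced. Step 11 is expected to be unselective with respect to the remote camphanate, so the diastereomer of 19 with the mirror-image core should form alongside it. Only 19 is carried on; the other diastereomer is removed by chromatography in step 11 and is given no number.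

Step 1
Reactants: 1 2-bromo-1,4-dimethoxybenzene; 2 furan
Product: 4 5,8-dimethoxy-1,4-dihydro-1,4-epoxynaphthalene (meso), via 3,6-dimethoxybenzyne 3 (not isolated)
Conditions: LiN(i-Pr)2 (lithium diisopropylamide, 1.2 equiv), furan (excess), THF, −78 → 23 °C
Reagents that add atoms: none
Why: Deprotonation between Br and OMe and loss of LiBr give the symmetrical aryne, which furan traps in an aryne Diels–Alder reaction; the cis bridge is the only stereochemical outcome possible.

Step 2
Reactants: 4 5,8-dimethoxy-1,4-dihydro-1,4-epoxynaphthalene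
Product: 5 5,8-dimethoxynaphthalen-1-ol
Conditions: conc. HCl (cat.), MeOH, 23 → 50 °C
Reagents that add atoms: none
Why: Acid-catalysed opening of the oxygen bridge and aromatisation (epoxynaphthalene-to-1-naphthol isomerisation) should give one naphthol because the substrate is symmetrical.

Step 3
Reactants: 5 5,8-dimethoxynaphthalen-1-ol
Product: 6 4-bromo-5,8-dimethoxynaphthalen-1-ol
Conditions: NBS (1.0 equiv), MeCN, −20 → 0 °C
Reagents that add atoms: N-bromosuccinimide, O=C1CCC(=O)N1Br
Why: Electrophilic aromatic bromination should go para to the free naphthol hydroxyl, the most activated position.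

Step 4
Reactants: 6 4-bromo-5,8-dimethoxynaphthalen-1-ol
Product: 7 4-bromo-2-chloro-5,8-dimethoxynaphthalen-1-ol
Conditions: NCS (1.05 equiv), MeCN, 23 °C
Reagents that add atoms: N-chlorosuccinimide, O=C1CCC(=O)N1Cl
Why: With the para position blocked, electrophilic chlorination of the naphthol ring can only take the ortho position C2.

Step 5
Reactants: 8 2-chloro-1,4-dimethoxybenzene
Product: 9 1-(4-chloro-2,5-dimethoxyphenyl)ethan-1-one
Conditions: AcCl, AlCl3, CH2Cl2, 0 °C
Reagents that add atoms: acetyl chloride, CC(Cl)=O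
Why: Friedel–Crafts acylation should occur para to chlorine and ortho to a methoxy group, the usual site of electrophilic attack on this arene.

Step 6
Reactants: 7 4-bromo-2-chloro-5,8-dimethoxynaphthalen-1-ol; 9 1-(4-chloro-2,5-dimethoxyphenyl)ethan-1-one
Product: 11 2-chloro-4-[1-(4-chloro-2,5-dimethoxyphenyl)ethenyl]-5,8-dimethoxynaphthalen-1-ol, via tertiary carbinol 10 (not isolated)
Conditions: n-BuLi (2.2 equiv), THF, −78 °C; CeCl3, −78 °C; 9, −78 → 0 °C; aq. NH4Cl; then p-TsOH·H2O (cat.), toluene, 50 °C
Reagents that add atoms: none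
Why: Bromine–lithium exchange on the lithium naphthoxide, transmetalation to the less basic organocerium reagent, 1,2-addition to the enolisable ketone and acid-catalysed E1 dehydration of the doubly benzylic carbinol should give the 1,1-diarylethylene.

Step 7
Reactants: 11 2-chloro-4-[1-(4-chloro-2,5-dimethoxyphenyl)ethenyl]-5,8-dimethoxynaphthalen-1-ol
Product: 12 (1S,4R)-camphanate ester of 11 at the naphthol oxygen
Conditions: (1S)-(−)-camphanic chloride, Et3N, DMAP (cat.), CH2Cl2, 23 °C
Reagents that add atoms: (1S,4R)-camphanic chloride, CC1(C)[C@@]2(C)CC[C@]1(C(=O)Cl)OC2=O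
Why: DMAP-catalysed esterification masks the naphthol against oxidation in step 8 and installs the camphanoyl group as the resolving handle.

Step 8
Reactants: 12 camphanate of the diarylethylene
Product: 13 bis-quinone: 6-chloro-8-[1-(4-chloro-3,6-dioxocyclohexa-1,4-dien-1-yl)ethenyl]-1,4-dioxo-1,4-dihydronaphthalen-5-yl (1S,4R)-camphanate
Conditions: (NH4)2Ce(NO3)6 (5 equiv), MeCN/H2O, 0 °C; product used at once
Reagents that add atoms: water, O
Why: Oxidative demethylation of both para-dimethoxy rings by tetravalent cerium, with water supplying the new carbonyl oxygens, should give the bis-quinone while the acylated naphthol oxygen stays untouched.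

Step 9
Reactants: 14 trimethyl(vinyloxy)silane
Product: 15 2-(phenylselanyl)acetaldehyde
Conditions: PhSeCl, CH2Cl2, −78 → 0 °C
Reagents that add atoms: benzeneselenenyl chloride, Cl[Se]c1ccccc1
Why: Electrophilic alpha-selenenylation of the silyl enol ether with loss of Me3SiCl should give the alpha-selanyl aldehyde.

Step 10
Reactants: 15 2-(phenylselanyl)acetaldehyde
Product: 16 (Z)-tert-butyldimethyl{[2-(phenylselanyl)ethenyl]oxy}silane
Conditions: TBSOTf, Et3N, CH2Cl2, 0 °C
Reagents that add atoms: tert-butyldimethylsilyl trifluoromethanesulfonate, CC(C)(C)[Si](C)(C)OS(=O)(=O)C(F)(F)F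
Why: Soft enolisation and O-silylation of the aldehyde should give mainly the (Z)-silyl enol ether, the isomer needed for the cis C3′/C4′ relationship.

Step 11
Reactants: 13 bis-quinone; 16 (Z)-2-selanyl silyl enol ether
Product: 19 pentacyclic selenide ketal camphanate (target core configuration; C4′–OSi anti to C1′–O; C3′–SePh cis to C4′–OSi; C2=C3 enone; free C5′ phenol), via Diels–Alder adduct 17 (not isolated), via o-quinone methide 18 (not isolated)
Conditions: 16 (3 equiv), toluene, 60 °C, dark; then PPTS (cat.), 23 °C; chromatographic separation of the two camphanate diastereomers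
Reagents that add atoms: none
Why: The electron-poor diene C4a′=C8a′–C1′=C2′ of the vinylquinone and the electron-rich enol ether combine in an inverse-electron-demand Diels–Alder reaction in which the selanyl-bearing nucleophilic carbon C3′ bonds to the open CH2 terminus C2′ (larger LUMO coefficient, less hindrance) and the silyloxy carbon C4′ to C4a′; enolisation of adduct 17 gives o-quinone methide 18, whose C1′ is attacked by the oxygen of the peri C4 ketone, and the C8′ phenoxide then closes onto the resulting oxocarbenium ion. The closest known reactions are the vinylquinone Diels–Alder reaction with interception of the isoquinone methide by an oxygen nucleophile and the formal hetero-[4+2] addition of carbonyl groups to o-quinone methides. Ring C closes by the suprafacial [4+2] cycloaddition, the five-membered C1′–O–C4 ring by 5-exo-trig attack of the carbonyl oxygen on the methide, and the 1,3-dioxin ring by 6-endo-trig attack of the phenoxide on the oxocarbenium carbon C4. C4′ is set in the cycloaddition and is cis to C3′–Se because the (Z)-enol ether adds suprafacially; the ketone oxygen then adds to C1′ on the face opposite to these two cis substituents, which puts C1′–O anti to C4′–OSi, and the configuration of ketal carbon C4 follows from that of C1′ because the bicyclic cage allows no other. The step needs regioselectivity (C3′ to C2′), periselectivity over dimerisation of the vinylquinone and over polar addition of the enol ether to the quinone ring, and the 1,4-anti relay; the bulky selanyl group on the nucleophilic carbon, the excess of dienophile and the absence of Lewis acid are meant to secure them. The remote camphanate cannot bias the diene faces, so the diastereomer with the mirror-image core should form in equal amount and is removed by chromatography at this stage.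

Step 12
Reactants: 19 pentacyclic selenide ketal camphanate
Product: 21 C2′=C3′ alkene ketal camphanate (C4′–OSi and C2=C3 enone retained), via selenoxide 20 (not isolated)
Conditions: mCPBA (1.05 equiv), CH2Cl2, −78 °C; then pyridine, −78 → 23 °C
Reagents that add atoms: none
Why: Oxidation to the selenoxide and syn elimination (selenoxide elimination) can only remove a C2′ hydrogen, because the C4′ hydrogen is trans to selenium, so the C2′=C3′ alkene should form regiospecifically with no stereocentre touched.

Step 13
Reactants: 21 alkene ketal camphanate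
Product: 23 (2S,3R)-2,3-epoxy ketone with free C8 phenol (C2′=C3′ alkene and C4′–OSi retained), via phenol enone 22 (not isolated)
Conditions: LiOH, 30% H2O2, THF/H2O, 0 °C; aq. NH4Cl
Reagents that add atoms: hydrogen peroxide, OO
Why: In a Weitz–Scheffer nucleophilic epoxidation, hydroperoxide should add to C3 of the enone on the face anti to the pseudoaxial C4–O–C8′ bond and ring B, setting C2 and C3, while the aryl camphanate is cleaved by perhydrolysis.

Step 14
Reactants: 23 2,3-epoxy ketone alkene
Product: 24 bis-epoxide 4′-O-tert-butyldimethylsilyl ether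
Conditions: mCPBA, CH2Cl2, 0 → 23 °C
Reagents that add atoms: 3-chloroperoxybenzoic acid, OOC(=O)c1cccc(Cl)c1
Why: Prilezhaev epoxidation of the isolated cis-alkene should occur anti to the bulky C4′ silyloxy group and the C5 aryl bridge, that is on the face of the C1′–O bond, setting C2′ and C3′.

Step 15
Reactants: 24 bis-epoxide silyl ether
Product: 25 CNP0289684.3
Conditions: HF·pyridine, pyridine, THF, 0 → 23 °C
Reagents that add atoms: none
Why: Buffered fluoride cleavage of the secondary silyl ether (desilylation) should free the C4′ alcohol without touching the epoxides or the ketal.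

Compound list
1 | 2-bromo-1,4-dimethoxybenzene | COc1ccc(OC)c(Br)c1 | starting material
2 | furan | c1ccoc1 | starting material
3 | 3,6-dimethoxybenzyne | COC1=CC=C(OC)C#C1 | intermediate (not isolated)
4 | 5,8-dimethoxy-1,4-dihydro-1,4-epoxynaphthalene (meso) | COc1ccc(OC)c2[C@@H]3C=C[C@@H](O3)c12 | intermediate
5 | 5,8-dimethoxynaphthalen-1-ol | COc1ccc(OC)c2c(O)cccc12 | intermediate
6 | 4-bromo-5,8-dimethoxynaphthalen-1-ol | COc1ccc(OC)c2c(O)ccc(Br)c12 | intermediate
7 | 4-bromo-2-chloro-5,8-dimethoxynaphthalen-1-ol | COc1ccc(OC)c2c(O)c(Cl)cc(Br)c12 | intermediate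
8 | 2-chloro-1,4-dimethoxybenzene | COc1ccc(OC)c(Cl)c1 | starting material
9 | 1-(4-chloro-2,5-dimethoxyphenyl)ethan-1-one | CC(=O)c1cc(OC)c(Cl)cc1OC | intermediate
10 | racemic 1-(4-chloro-2,5-dimethoxyphenyl)-1-(3-chloro-4-hydroxy-5,8-dimethoxynaphthalen-1-yl)ethan-1-ol | CC(O)(c1cc(OC)c(Cl)cc1OC)c1cc(Cl)c(O)c2c(OC)ccc(OC)c12 | intermediate (not isolated)
11 | 2-chloro-4-[1-(4-chloro-2,5-dimethoxyphenyl)ethenyl]-5,8-dimethoxynaphthalen-1-ol | C=C(c1cc(OC)c(Cl)cc1OC)c1cc(Cl)c(O)c2c(OC)ccc(OC)c12 | intermediate
12 | (1S,4R)-camphanate of 11 | C=C(c1cc(OC)c(Cl)cc1OC)c1cc(Cl)c(OC(=O)[C@@]34CC[C@@](C)(C(=O)O3)C4(C)C)c2c(OC)ccc(OC)c12 | intermediate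
13 | bis-quinone, 6-chloro-8-[1-(4-chloro-3,6-dioxocyclohexa-1,4-dien-1-yl)ethenyl]-1,4-dioxo-1,4-dihydronaphthalen-5-yl (1S,4R)-camphanate | C=C(C1=CC(=O)C(Cl)=CC1=O)c1cc(Cl)c(OC(=O)[C@@]34CC[C@@](C)(C(=O)O3)C4(C)C)c2C(=O)C=CC(=O)c12 | intermediate
14 | trimethyl(vinyloxy)silane | C=CO[Si](C)(C)C | starting material
15 | 2-(phenylselanyl)acetaldehyde | O=CC[Se]c1ccccc1 | intermediate
16 | (Z)-tert-butyldimethyl{[2-(phenylselanyl)ethenyl]oxy}silane | CC(C)(C)[Si](C)(C)O/C=C\[Se]c1ccccc1 | intermediate
17 | Diels–Alder adduct (C4a′–H trans to C4′–OSi, C3′–Se cis to C4′–OSi, exocyclic C1′=C8a′) | O=C1C=C(Cl)C(=O)[C@@H]2[C@H](O[Si](C)(C)C(C)(C)C)[C@H]([Se]c3ccccc3)CC(c3cc(Cl)c(OC(=O)[C@@]45CC[C@@](C)(C(=O)O4)C5(C)C)c4C(=O)C=CC(=O)c34)=C12 | intermediate (not isolated)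
18 | o-quinone methide (C5′ enol, C8′ carbonyl, C1′=C8a′) | O=C1C=C(Cl)C(O)=C2[C@H](O[Si](C)(C)C(C)(C)C)[C@H]([Se]c3ccccc3)CC(c3cc(Cl)c(OC(=O)[C@@]45CC[C@@](C)(C(=O)O4)C5(C)C)c4C(=O)C=CC(=O)c34)=C12 | intermediate (not isolated)
19 | pentacyclic selenide ketal, target core configuration, C8 camphanate, C4′–OTBS, C3′–SePh | O=C1c2c(OC(=O)[C@@]67CC[C@@](C)(C(=O)O6)C7(C)C)c(Cl)cc3c2[C@@]2(Oc4cc(Cl)c(O)c5c4[C@]3(O2)C[C@@H]([Se]c4ccccc4)[C@H]5O[Si](C)(C)C(C)(C)C)C=C1 | intermediate
20 | selenoxide of 19 (mixture at selenium) | O=C1c2c(OC(=O)[C@@]67CC[C@@](C)(C(=O)O6)C7(C)C)c(Cl)cc3c2[C@@]2(Oc4cc(Cl)c(O)c5c4[C@]3(O2)C[C@@H]([Se](=O)c4ccccc4)[C@H]5O[Si](C)(C)C(C)(C)C)C=C1 | intermediate (not isolated)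
21 | C2′=C3′ alkene ketal, C8 camphanate, C4′–OTBS | O=C1c2c(OC(=O)[C@@]67CC[C@@](C)(C(=O)O6)C7(C)C)c(Cl)cc3c2[C@@]2(Oc4cc(Cl)c(O)c5c4[C@]3(O2)C=C[C@H]5O[Si](C)(C)C(C)(C)C)C=C1 | intermediate
22 | phenol enone (camphanate removed) | O=C1c2c(O)c(Cl)cc3c2[C@@]2(Oc4cc(Cl)c(O)c5c4[C@]3(O2)C=C[C@H]5O[Si](C)(C)C(C)(C)C)C=C1 | intermediate (not isolated)
23 | (2S,3R)-2,3-epoxy ketone with C2′=C3′ alkene and C4′–OTBS | O=C1c2c(O)c(Cl)cc3c2[C@@]2(Oc4cc(Cl)c(O)c5c4[C@]3(O2)C=C[C@H]5O[Si](C)(C)C(C)(C)C)[C@@H]2O[C@H]12 | intermediate
24 | bis-epoxide 4′-O-tert-butyldimethylsilyl ether | O=C1c2c(O)c(Cl)cc3c2[C@@]2(Oc4cc(Cl)c(O)c5c4[C@]3(O2)[C@@H]2O[C@@H]2[C@H]5O[Si](C)(C)C(C)(C)C)[C@@H]2O[C@H]12 | intermediate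
25 | CNP0289684.3 | O=C1c2c(O)c(Cl)cc3c2[C@@]2(Oc4cc(Cl)c(O)c5c4[C@]3(O2)[C@@H]2O[C@@H]2[C@H]5O)[C@@H]2O[C@H]12 | target

Total step count: 15. Longest linear sequence: 12 steps (steps 1–4, 6–8, 11–15).

Steps most likely to fail

Step 11. The 1,2-disubstituted enol ether may add too slowly to the hindered 1,1-disubstituted diene, so that dimerisation of the vinylquinone or polar addition to the quinone ring takes over; the anti relay from C3′/C4′ to C1′ may also be eroded. Fallback, from 12 back to 21: the leaving group is moved to the diene and the unhindered parent enol ether is used. Vinylic bromination of 12 with NBS (addition–elimination) should give the 2-bromo-1,1-diarylethylene F1; the isomer with bromine trans to the ring B aryl is the one that can reach the s-cis diene. Oxidation with (NH4)2Ce(NO3)6 should then give the bromovinyl bis-quinone F2. The same cycloaddition/ketalisation with commercial tert-butyldimethyl(vinyloxy)silane, followed by the same chromatographic separation of the two camphanate diastereomers, should give the C2′ bromide F3. E2 dehydrobromination with DBU, for which only C3′ hydrogens are available, returns to alkene 21.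

Step 8. The electron-rich 1,1-diarylethylene may be over-oxidised, or the vinylquinone may dimerise during the aqueous oxidation and isolation. Fallback, from 10 back to 13: the oxidation is done before the alkene exists. Carbinol 10 is isolated instead of dehydrated, and its naphthol is acylated with (1S)-camphanic chloride to the camphanate carbinol F4. Oxidation with (NH4)2Ce(NO3)6 should give the bis-quinone carbinol F5. Syn dehydration with methyl N-(triethylammoniosulfonyl)carbamate under neutral, anhydrous conditions should then release 13 in the flask in which step 11 is run.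

Step 14. The peracid may be delivered to the wrong face of the C2′=C3′ alkene, and the electron-rich ring B phenol may be oxidised on long exposure. Fallback, from 23 back to 24: a halohydrin route, which places the oxygen on the face opposite to the one the electrophile attacks first. NBS in aqueous THF should give the trans bromohydrin F6 by anti opening of the bromonium ion with water at the less hindered C3′, and K2CO3 should close it to epoxide 24.

Further compounds
F1 | step 11 | 2-bromovinyl analogue of 12 (Br trans to the ring B aryl) | Br/C=C(/c1cc(OC)c(Cl)cc1OC)c1cc(Cl)c(OC(=O)[C@@]34CC[C@@](C)(C(=O)O3)C4(C)C)c2c(OC)ccc(OC)c12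
F2 | step 11 | 2-bromovinyl analogue of bis-quinone 13 | Br/C=C(/C1=CC(=O)C(Cl)=CC1=O)c1cc(Cl)c(OC(=O)[C@@]34CC[C@@](C)(C(=O)O3)C4(C)C)c2C(=O)C=CC(=O)c12
F3 | step 11 | pentacyclic C2′ bromide ketal (Br cis to C4′–OTBS, C3′ unsubstituted) | O=C1c2c(OC(=O)[C@@]67CC[C@@](C)(C(=O)O6)C7(C)C)c(Cl)cc3c2[C@@]2(Oc4cc(Cl)c(O)c5c4[C@]3(O2)[C@@H](Br)C[C@H]5O[Si](C)(C)C(C)(C)C)C=C1
F4 | step 8 | camphanate of carbinol 10 (both carbinol epimers) | CC(O)(c1cc(OC)c(Cl)cc1OC)c1cc(Cl)c(OC(=O)[C@@]34CC[C@@](C)(C(=O)O3)C4(C)C)c2c(OC)ccc(OC)c12
F5 | step 8 | bis-quinone tertiary carbinol (both carbinol epimers) | CC(O)(C1=CC(=O)C(Cl)=CC1=O)c1cc(Cl)c(OC(=O)[C@@]34CC[C@@](C)(C(=O)O3)C4(C)C)c2C(=O)C=CC(=O)c12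
F6 | step 14 | trans bromohydrin of 23 (C2′–Br syn to C4′–OTBS, C3′–OH anti) | O=C1c2c(O)c(Cl)cc3c2[C@@]2(Oc4cc(Cl)c(O)c5c4[C@]3(O2)[C@@H](Br)[C@H](O)[C@H]5O[Si](C)(C)C(C)(C)C)[C@@H]2O[C@H]12
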